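**Plan**
- Retrosynthesis: the nine O-methyl groups are restored, a CO2Me is put back on C6 of ring A (the 2,4,6-trihydroxyphenoxy ring), and ring A is opened at its C1–C6 bond. The open chain is then cut at C3–C4 and at the O–C2 ether bond, and the diaryl ether C–O bonds B–C, C–D and D–E are cut last.
- Enabling feature: in ring A the ether carbon C2 lies between the hydroxylated C1 and C3, with C5–OH para to it. Ring A is therefore the enol form of a 2-aryloxy-3,5-dioxoheptanedioate in which C2 is the α-carbon of a 1,3-dicarbonyl, so the hindered ether can enter as a malonate carbon.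
- Forward: ring E phenol → ED → CDE → BCDE by three rounds of copper-catalysed etherification with a bromobenzaldehyde (rings D, C, B) and Baeyer–Villiger unmasking of the next phenol. Then chloromalonate O-alkylation, extension by a C4 acetoacetate unit, Claisen closure of ring A (the only ring built from acyclic carbons), decarboxylation and ninefold demethylation.
- Stereochemistry: the target is achiral; the single chain stereocentre (C2) is carried as the racemate and vanishes on aromatisation.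

Key step: step 10

Remark: Ar denotes the nonamethyl BCDE group 4-{2-[3,5-dimethoxy-4-(3,4,5-trimethoxyphenoxy)phenoxy]-3,5-dimethoxyphenoxy}-3,5-dimethoxyphenyl. Compounds 15 and 17–19 are racemic, 20 is a diastereomer mixture, and diene 16 is used as the commercial isomer mixture, since its geometry is lost in the product.

**Route**

Step 1
Reactants: 1 3,4,5-trimethoxyphenol; 2 4-bromo-3,5-dimethoxybenzaldehyde
Product: 3 3,5-dimethoxy-4-(3,4,5-trimethoxyphenoxy)benzaldehyde
Conditions: CuI (10 mol%), N,N-dimethylglycine hydrochloride (30 mol%), Cs2CO3, 1,4-dioxane, 100 °C, Ar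
Reagents that add atoms: none
Why: Ullmann-type copper-catalysed C–O coupling: the unhindered, electron-rich phenoxide of 1 should displace bromide from 2, whose para-formyl group activates the C–Br bond enough to offset the two flanking methoxy groups, and the non-enolisable aldehyde tolerates Cs2CO3.

Step 2
Reactants: 3 3,5-dimethoxy-4-(3,4,5-trimethoxyphenoxy)benzaldehyde
Product: 5 3,5-dimethoxy-4-(3,4,5-trimethoxyphenoxy)phenol, via aryl formate 4 (not isolated)
Conditions: mCPBA, CH2Cl2, 0 °C→rt; then K2CO3 (cat.), MeOH, rt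
Reagents that add atoms: mCPBA (3-chloroperbenzoic acid), O=C(OO)c1cccc(Cl)c1
Why: Baeyer–Villiger oxidation with a Dakin-type outcome: the electron-rich trioxygenated aryl group migrates in preference to hydride, and mild methanolysis of the formate should free the phenol without touching the diaryl ether.

Step 3
Reactants: 5 3,5-dimethoxy-4-(3,4,5-trimethoxyphenoxy)phenol; 6 2-bromo-3,5-dimethoxybenzaldehyde
Product: 7 2-[3,5-dimethoxy-4-(3,4,5-trimethoxyphenoxy)phenoxy]-3,5-dimethoxybenzaldehyde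
Conditions: CuI (10 mol%), N,N-dimethylglycine hydrochloride (30 mol%), Cs2CO3, 1,4-dioxane, 100 °C, Ar
Reagents that add atoms: none
Why: Ullmann-type coupling: phenol 5 is unhindered and the ortho-formyl group of 6 activates the C–Br bond lying between CHO and OMe, which places the ring D oxygen on C2 of ring C.

Step 4
Reactants: 7 2-[3,5-dimethoxy-4-(3,4,5-trimethoxyphenoxy)phenoxy]-3,5-dimethoxybenzaldehyde
Product: 9 2-[3,5-dimethoxy-4-(3,4,5-trimethoxyphenoxy)phenoxy]-3,5-dimethoxyphenol, via aryl formate 8 (not isolated)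
Conditions: mCPBA, CH2Cl2, 0 °C→rt; then K2CO3 (cat.), MeOH, rt
Reagents that add atoms: mCPBA (3-chloroperbenzoic acid), O=C(OO)c1cccc(Cl)c1
Why: Baeyer–Villiger oxidation: the ortho-aryloxy-substituted aryl group should migrate to oxygen, so that after methanolysis the formyl carbon is exchanged for the C1 hydroxyl of ring C.

Step 5
Reactants: 9 2-[3,5-dimethoxy-4-(3,4,5-trimethoxyphenoxy)phenoxy]-3,5-dimethoxyphenol; 2 4-bromo-3,5-dimethoxybenzaldehyde
Product: 10 4-{2-[3,5-dimethoxy-4-(3,4,5-trimethoxyphenoxy)phenoxy]-3,5-dimethoxyphenoxy}-3,5-dimethoxybenzaldehyde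
Conditions: CuI (20 mol%), N,N-dimethylglycine hydrochloride (60 mol%), Cs2CO3, 1,4-dioxane, 105 °C, Ar
Reagents that add atoms: none
Why: Ullmann-type coupling with the bromide of step 1 and the more encumbered ortho-aryloxy phenol 9; the para-formyl activation of 2 is relied on to form the tri-ortho-substituted ether between rings B and C.

Step 6
Reactants: 10 4-{2-[3,5-dimethoxy-4-(3,4,5-trimethoxyphenoxy)phenoxy]-3,5-dimethoxyphenoxy}-3,5-dimethoxybenzaldehyde
Product: 12 4-{2-[3,5-dimethoxy-4-(3,4,5-trimethoxyphenoxy)phenoxy]-3,5-dimethoxyphenoxy}-3,5-dimethoxyphenol (ArOH), via aryl formate 11 (not isolated)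
Conditions: mCPBA, CH2Cl2, 0 °C→rt; then K2CO3 (cat.), MeOH, rt
Reagents that add atoms: mCPBA (3-chloroperbenzoic acid), O=C(OO)c1cccc(Cl)c1
Why: Baeyer–Villiger oxidation as in step 2 on the same 4-aryloxy-3,5-dimethoxybenzaldehyde pattern; it should give the ring B phenol, which is meta to both methoxy groups and therefore unhindered.

Step 7
Reactants: 12 ArOH; 13 dimethyl chloromalonate
Product: 14 dimethyl 2-(ArO)malonate
Conditions: K2CO3, acetone, reflux
Reagents that add atoms: none
Why: Williamson-type SN2 alkylation of an unhindered phenoxide with a doubly activated secondary chloride; it makes the ring B–O–C2 bond of the future ring A without any hindered aryl coupling.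

Step 8
Reactants: 14 dimethyl 2-(ArO)malonate
Product: 15 (±)-2-(ArO)-3-methoxy-3-oxopropanoic acid (malonic half ester)
Conditions: KOH (1.05 equiv), MeOH–THF, 0 °C→rt; then aq. HCl to pH 2, 0 °C
Reagents that add atoms: potassium hydroxide, [K+].[OH-]
Why: Selective mono-saponification of a symmetric malonate: after the first hydrolysis the carboxylate repels hydroxide, so one ester should survive; C2 becomes a stereocentre, formed as the racemate and erased in step 10.

Step 9
Reactants: 15 (±)-2-(ArO)-3-methoxy-3-oxopropanoic acid; 16 1-methoxy-1,3-bis(trimethylsilyloxy)buta-1,3-diene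
Product: 19 dimethyl (±)-2-(ArO)-3,5-dioxoheptanedioate, via acid chloride 17 (not isolated), via silyl enol ether 18 (not isolated)
Conditions: (COCl)2, DMF (cat.), CH2Cl2, 0 °C→rt, evaporate; then 16 (1.5 equiv), CH2Cl2, −78 °C→rt; aq. HCl work-up
Reagents that add atoms: none
Why: Acid chloride formation followed by γ-selective C-acylation of the 1,3-bis(silyloxy)diene (vinylogous Mukaiyama-type Claisen condensation), a known route to 3,5-dioxo esters that needs no base and so should leave the acidic aryloxymalonyl C–H of 17 untouched; C2 stays racemic.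

Step 10
Reactants: 19 dimethyl (±)-2-(ArO)-3,5-dioxoheptanedioate
Product: 21 methyl 3-(ArO)-2,4,6-trihydroxybenzoate, via cyclohexanetrione ester 20 (not isolated)
Conditions: Mg(OMe)2 (4 equiv), MeOH, reflux, Ar; then aq. HCl, 0 °C
Reagents that add atoms: none
Why: Mg(OMe)2 should convert 19 into a chelated polyenolate deprotonated at C4 and C6; the C6 carbanion, flanked by the C5 ketone and the C7 ester, adds to the C1 ester carbonyl and expels methoxide, which forms the C6–C1 bond and gives trione 20, whose enolisation to the arene 21 is irreversible. The closest known reaction type is the base-mediated Claisen (Dieckmann-type) cyclisation of poly-β-keto esters to phloroglucinols, the laboratory counterpart of the biosynthetic closure. Ring A closes by a 6-exo-trig acyl substitution, with C1–C6 in the ring and the leaving methoxide outside it. No stereocentre is set: C2 of 19 becomes sp2, and the two centres of 20 are lost on enolisation. The step needs C-acylation from C6 to win over O-acylation to a 4-hydroxy-2-pyrone and over closure from C2 onto C7. Mg(OMe)2 in methanol should reopen any pyrone to the chelated chain, the C2 closure gives a quaternary trione that cannot aromatise and can revert by retro-Claisen cleavage, and only the C6→C1 mode ends in the aromatic salicylate-type magnesium chelate, which drains the equilibria.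

Step 11
Reactants: 21 methyl 3-(ArO)-2,4,6-trihydroxybenzoate
Product: 23 2-(ArO)benzene-1,3,5-triol, via benzoic acid 22 (not isolated)
Conditions: KOH, degassed H2O–MeOH, reflux, Ar; then aq. HCl, 50 °C
Reagents that add atoms: none
Why: Saponification and protodecarboxylation: the phloroglucinol carboxylate reacts through its keto tautomer like a β-keto ester, and the free 2,4,6-trihydroxybenzoic acid should lose CO2 on mild warming in acid by ipso-protonation.

Step 12
Reactants: 23 2-(ArO)benzene-1,3,5-triol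
Product: 24 2-(4-{2-[3,5-dihydroxy-4-(3,4,5-trihydroxyphenoxy)phenoxy]-3,5-dihydroxyphenoxy}-3,5-dihydroxyphenoxy)benzene-1,3,5-triol (CNP0227069.0)
Conditions: BBr3 (excess), CH2Cl2, −78 °C→rt, Ar; H2O quench at 0 °C
Reagents that add atoms: none
Why: Lewis-acid ether cleavage (BBr3 demethylation): bromide attacks each O–CH3 carbon, whereas the diaryl ether bonds offer no sp3 carbon and should persist; exclusion of air protects the polyphenol.

**Compound list**
1 | 3,4,5-trimethoxyphenol | COc1cc(O)cc(OC)c1OC | starting material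
2 | 4-bromo-3,5-dimethoxybenzaldehyde | COc1cc(C=O)cc(OC)c1Br | starting material
3 | 3,5-dimethoxy-4-(3,4,5-trimethoxyphenoxy)benzaldehyde | COc1cc(C=O)cc(OC)c1Oc1cc(OC)c(OC)c(OC)c1 | intermediate
4 | 3,5-dimethoxy-4-(3,4,5-trimethoxyphenoxy)phenyl formate | COc1cc(OC=O)cc(OC)c1Oc1cc(OC)c(OC)c(OC)c1 | intermediate (not isolated)
5 | 3,5-dimethoxy-4-(3,4,5-trimethoxyphenoxy)phenol | COc1cc(O)cc(OC)c1Oc1cc(OC)c(OC)c(OC)c1 | intermediate
6 | 2-bromo-3,5-dimethoxybenzaldehyde | COc1cc(C=O)c(Br)c(OC)c1 | starting material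
7 | 2-[3,5-dimethoxy-4-(3,4,5-trimethoxyphenoxy)phenoxy]-3,5-dimethoxybenzaldehyde | COc1cc(C=O)c(Oc2cc(OC)c(Oc3cc(OC)c(OC)c(OC)c3)c(OC)c2)c(OC)c1 | intermediate
8 | 2-[3,5-dimethoxy-4-(3,4,5-trimethoxyphenoxy)phenoxy]-3,5-dimethoxyphenyl formate | COc1cc(OC=O)c(Oc2cc(OC)c(Oc3cc(OC)c(OC)c(OC)c3)c(OC)c2)c(OC)c1 | intermediate (not isolated)
9 | 2-[3,5-dimethoxy-4-(3,4,5-trimethoxyphenoxy)phenoxy]-3,5-dimethoxyphenol | COc1cc(O)c(Oc2cc(OC)c(Oc3cc(OC)c(OC)c(OC)c3)c(OC)c2)c(OC)c1 | intermediate
10 | 4-{2-[3,5-dimethoxy-4-(3,4,5-trimethoxyphenoxy)phenoxy]-3,5-dimethoxyphenoxy}-3,5-dimethoxybenzaldehyde | COc1cc(C=O)cc(OC)c1Oc1cc(OC)cc(OC)c1Oc1cc(OC)c(Oc2cc(OC)c(OC)c(OC)c2)c(OC)c1 | intermediate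
11 | 4-{2-[3,5-dimethoxy-4-(3,4,5-trimethoxyphenoxy)phenoxy]-3,5-dimethoxyphenoxy}-3,5-dimethoxyphenyl formate | COc1cc(OC=O)cc(OC)c1Oc1cc(OC)cc(OC)c1Oc1cc(OC)c(Oc2cc(OC)c(OC)c(OC)c2)c(OC)c1 | intermediate (not isolated)
12 | 4-{2-[3,5-dimethoxy-4-(3,4,5-trimethoxyphenoxy)phenoxy]-3,5-dimethoxyphenoxy}-3,5-dimethoxyphenol (ArOH) | COc1cc(O)cc(OC)c1Oc1cc(OC)cc(OC)c1Oc1cc(OC)c(Oc2cc(OC)c(OC)c(OC)c2)c(OC)c1 | intermediate
13 | dimethyl chloromalonate | COC(=O)C(Cl)C(=O)OC | starting material
14 | dimethyl 2-(ArO)malonate | COC(=O)C(Oc1cc(OC)c(Oc2cc(OC)cc(OC)c2Oc2cc(OC)c(Oc3cc(OC)c(OC)c(OC)c3)c(OC)c2)c(OC)c1)C(=O)OC | intermediate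
15 | (±)-2-(ArO)-3-methoxy-3-oxopropanoic acid | COC(=O)C(Oc1cc(OC)c(Oc2cc(OC)cc(OC)c2Oc2cc(OC)c(Oc3cc(OC)c(OC)c(OC)c3)c(OC)c2)c(OC)c1)C(=O)O | intermediate
16 | 1-methoxy-1,3-bis(trimethylsilyloxy)buta-1,3-diene (isomer mixture) | COC(O[Si](C)(C)C)=CC(=C)O[Si](C)(C)C | starting material
17 | methyl (±)-2-(ArO)-3-chloro-3-oxopropanoate | COC(=O)C(Oc1cc(OC)c(Oc2cc(OC)cc(OC)c2Oc2cc(OC)c(Oc3cc(OC)c(OC)c(OC)c3)c(OC)c2)c(OC)c1)C(=O)Cl | intermediate (not isolated)
18 | dimethyl (±)-6-(ArO)-5-oxo-3-(trimethylsilyloxy)hept-2-enedioate (double-bond geometry not fixed) | COC(=O)C=C(O[Si](C)(C)C)CC(=O)C(Oc1cc(OC)c(Oc2cc(OC)cc(OC)c2Oc2cc(OC)c(Oc3cc(OC)c(OC)c(OC)c3)c(OC)c2)c(OC)c1)C(=O)OC | intermediate (not isolated)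
19 | dimethyl (±)-2-(ArO)-3,5-dioxoheptanedioate | COC(=O)CC(=O)CC(=O)C(Oc1cc(OC)c(Oc2cc(OC)cc(OC)c2Oc2cc(OC)c(Oc3cc(OC)c(OC)c(OC)c3)c(OC)c2)c(OC)c1)C(=O)OC | intermediate
20 | methyl 3-(ArO)-2,4,6-trioxocyclohexane-1-carboxylate (diastereomer mixture) | COC(=O)C1C(=O)CC(=O)C(Oc2cc(OC)c(Oc3cc(OC)cc(OC)c3Oc3cc(OC)c(Oc4cc(OC)c(OC)c(OC)c4)c(OC)c3)c(OC)c2)C1=O | intermediate (not isolated)
21 | methyl 3-(ArO)-2,4,6-trihydroxybenzoate | COC(=O)c1c(O)cc(O)c(Oc2cc(OC)c(Oc3cc(OC)cc(OC)c3Oc3cc(OC)c(Oc4cc(OC)c(OC)c(OC)c4)c(OC)c3)c(OC)c2)c1O | intermediate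
22 | 3-(ArO)-2,4,6-trihydroxybenzoic acid | OC(=O)c1c(O)cc(O)c(Oc2cc(OC)c(Oc3cc(OC)cc(OC)c3Oc3cc(OC)c(Oc4cc(OC)c(OC)c(OC)c4)c(OC)c3)c(OC)c2)c1O | intermediate (not isolated)
23 | 2-(ArO)benzene-1,3,5-triol | Oc1cc(O)c(Oc2cc(OC)c(Oc3cc(OC)cc(OC)c3Oc3cc(OC)c(Oc4cc(OC)c(OC)c(OC)c4)c(OC)c3)c(OC)c2)c(O)c1 | intermediate
24 | 2-(4-{2-[3,5-dihydroxy-4-(3,4,5-trihydroxyphenoxy)phenoxy]-3,5-dihydroxyphenoxy}-3,5-dihydroxyphenoxy)benzene-1,3,5-triol | Oc1cc(O)c(Oc2cc(O)c(Oc3cc(O)cc(O)c3Oc3cc(O)c(Oc4cc(O)c(O)c(O)c4)c(O)c3)c(O)c2)c(O)c1 | target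

**Count**
Total steps: 12. Longest linear sequence: 12 steps (1 → 24); compounds 2, 6, 13 and 16 are purchased.

**Steps most likely to fail**

Step 10. An enolate oxygen may acylate in place of C6 (lactonisation), or methoxide may cleave the chain by retro-Claisen reaction before the crowded C1 ester next to the aryloxy carbon is attacked. The fallback gives up the de novo ring and brings ring A in preformed. It sets out from phenol 12, which would be coupled with 2-iodo-1,3,5-trimethoxybenzene under Ullmann conditions (CuI, picolinic acid, K3PO4, DMSO, 100 °C) to the dodecamethyl ether 2-(ArO)-1,3,5-trimethoxybenzene F1. BBr3 in CH2Cl2 would then cleave all twelve methyl ethers, and the route is rejoined at target 24.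

Step 9. Acid chloride 17 may lose HCl to its ketene and oligomerise, or acylate its own electron-rich ring B (intramolecular Friedel–Crafts closure), or the diene may be protonated before C-acylation. The fallback avoids any activated acid and builds ring A by a [3+3] double Claisen condensation. It sets out from malonate 14, which would be heated with dimethyl 3-oxopentanedioate and NaOMe in MeOH so that both methylene groups of the oxoglutarate acylate on the two malonate esters. This should give dimethyl 5-(ArO)-2,4,6-trihydroxybenzene-1,3-dicarboxylate F2. Hydrolysis with aqueous KOH and double decarboxylation on acidification would rejoin the route at triol 23.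

Step 5. Copper insertion into the doubly ortho-substituted C–Br bond may be too slow against the bulky ortho-aryloxy phenoxide, so that debromination of 2 and decay of the aldehyde take over. The fallback reverses the polarity of the partners. It sets out from phenol 9, which would be converted with Tf2O and pyridine into 2-[3,5-dimethoxy-4-(3,4,5-trimethoxyphenoxy)phenoxy]-3,5-dimethoxyphenyl trifluoromethanesulfonate F3. Miyaura borylation (Pd(dppf)Cl2, bis(pinacolato)diboron, KOAc, dioxane, 90 °C) would give the pinacol boronate 2-{2-[3,5-dimethoxy-4-(3,4,5-trimethoxyphenoxy)phenoxy]-3,5-dimethoxyphenyl}-4,4,5,5-tetramethyl-1,3,2-dioxaborolane F4. Chan–Lam coupling of F4 with the hindered phenol 4-hydroxy-3,5-dimethoxybenzaldehyde (Cu(OAc)2, pyridine, B(OH)3, MeCN, air) would rejoin the route at aldehyde 10.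

**Further compounds**
F1 | step 10 | 2-(ArO)-1,3,5-trimethoxybenzene | COc1cc(OC)c(Oc2cc(OC)c(Oc3cc(OC)cc(OC)c3Oc3cc(OC)c(Oc4cc(OC)c(OC)c(OC)c4)c(OC)c3)c(OC)c2)c(OC)c1
F2 | step 9 | dimethyl 5-(ArO)-2,4,6-trihydroxybenzene-1,3-dicarboxylate | COC(=O)c1c(O)c(C(=O)OC)c(O)c(Oc2cc(OC)c(Oc3cc(OC)cc(OC)c3Oc3cc(OC)c(Oc4cc(OC)c(OC)c(OC)c4)c(OC)c3)c(OC)c2)c1O
F3 | step 5 | 2-[3,5-dimethoxy-4-(3,4,5-trimethoxyphenoxy)phenoxy]-3,5-dimethoxyphenyl trifluoromethanesulfonate | COc1cc(OS(=O)(=O)C(F)(F)F)c(Oc2cc(OC)c(Oc3cc(OC)c(OC)c(OC)c3)c(OC)c2)c(OC)c1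
F4 | step 5 | 2-{2-[3,5-dimethoxy-4-(3,4,5-trimethoxyphenoxy)phenoxy]-3,5-dimethoxyphenyl}-4,4,5,5-tetramethyl-1,3,2-dioxaborolane | COc1cc(B2OC(C)(C)C(C)(C)O2)c(Oc2cc(OC)c(Oc3cc(OC)c(OC)c(OC)c3)c(OC)c2)c(OC)c1
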